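The pyran ring (ring C) of the flavan unit is cut at its two bonds to ring A, C4–C4a and O1–C8a. These sit on neighbouring ring-A carbons beside the C5 oxygen, the pattern of a 3-alkoxybenzyne. In the key step such an aryne, released from a silyl triflate, adds the C=O group of a cinnamaldehyde in a formal [2+2] reaction; the benzoxete opens to an ortho-quinone methide and recloses to a flav-3-ene. Both bonds thus form in one operation, while the aldehyde C=O bond breaks and its oxygen becomes O1, bonded to C2. The same aryne precursor later annulates the benzofuranone, after a Norrish–Yang photocyclization has closed the dihydrofuran.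

Key step: step 6

Remarks before the steps:
- Locants: chroman numbering (O1, C2, C3, C4, C4a, C5–C8, C8a) is used up to 22. Compounds 24–26 are numbered as furo[2,3-h]chromenes (O7, C8 and C9 are the furan atoms). In 27 and 28 the primed locants belong to the furochromene half.
- Assumption: (R,R)-Ph-BPE is taken as the ligand enantiomer matched to (2S)-16 in step 7; if the sense proves opposite, its antipode is used.
- Assumption: 4-(benzyloxy)benzyl aryl ethers behave like 4-methoxybenzyl aryl ethers (stable to base, fluoride and organolithiums at −78 °C, cleaved by hydrogenolysis).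

Step 1
Reactants: 1 phloroglucinol; 2 4-(benzyloxy)benzyl chloride
Product: 3 3,5-bis{[4-(benzyloxy)benzyl]oxy}phenol
Conditions: 2 (2.0 equiv), K2CO3 (2.2 equiv), DMF, 25 °C; chromatography to remove mono- and tris-ether
Reagents that add atoms: none
Why: Williamson ether synthesis run statistically on three equivalent phenols should give a separable bis-ether, whose two identical ether groups later serve as the C5 protecting group and as the source of the benzylic carbon and aryl ring of the dihydrofuran.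

Step 2
Reactants: 3 3,5-bis{[4-(benzyloxy)benzyl]oxy}phenol
Product: 4 3,5-bis{[4-(benzyloxy)benzyl]oxy}phenyl N-isopropylcarbamate
Conditions: isopropyl isocyanate (1.5 equiv), Et3N (0.2 equiv), CH2Cl2, 25 °C
Reagents that add atoms: isopropyl isocyanate, CC(C)N=C=O
Why: Base-catalysed addition of the phenol to the isocyanate (carbamoylation) installs a directing group that can later be removed under mild, non-acidic conditions.

Step 3
Reactants: 4 3,5-bis{[4-(benzyloxy)benzyl]oxy}phenyl N-isopropylcarbamate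
Product: 8 3,5-bis{[4-(benzyloxy)benzyl]oxy}-2-(trimethylsilyl)phenyl N-isopropylcarbamate, via N-silyl carbamate 5 (not isolated), via aryllithium 6 (not isolated), via bis-silyl carbamate 7 (not isolated)
Conditions: TBSOTf, TMEDA, Et2O, 0→25 °C; n-BuLi, TMEDA, −78 °C; TMSCl, −78→25 °C; aq. NH4Cl
Reagents that add atoms: chlorotrimethylsilane, C[Si](C)(C)Cl
Why: Directed ortho-metalation: the carbamate, N-silylated in the flask so that its N–H does not consume base, and the flanking ether jointly direct n-BuLi to C2, the aryllithium is silylated by TMSCl, and the N–Si bond is hydrolysed on work-up.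

Step 4
Reactants: 8 3,5-bis{[4-(benzyloxy)benzyl]oxy}-2-(trimethylsilyl)phenyl N-isopropylcarbamate
Product: 10 3,5-bis{[4-(benzyloxy)benzyl]oxy}-2-(trimethylsilyl)phenyl trifluoromethanesulfonate, via silyl phenol 9 (not isolated)
Conditions: DBU, Et2NH, MeCN, 40 °C; then PhNTf2, 25 °C
Reagents that add atoms: N-phenylbis(trifluoromethanesulfonimide), O=S(=O)(N(c1ccccc1)S(=O)(=O)C(F)(F)F)C(F)(F)F
Why: Carbamate cleavage by elimination (E1cB) with DBU, diethylamine trapping the isopropyl isocyanate as a urea, frees the ortho-silyl phenoxide, which is O-sulfonylated by PhNTf2 to the ortho-silylaryl triflate.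

Step 5
Reactants: 11 4-(benzyloxy)benzaldehyde
Product: 12 (E)-3-[4-(benzyloxy)phenyl]prop-2-enal
Conditions: Ph3P=CHCHO (1.05 equiv), toluene, 80 °C
Reagents that add atoms: (triphenylphosphoranylidene)acetaldehyde, O=CC=P(c1ccccc1)(c1ccccc1)c1ccccc1
Why: Wittig olefination with the stabilised formyl ylide should give the (E)-enal, one equivalent of ylide limiting further homologation.

Step 6
Reactants: 10 3,5-bis{[4-(benzyloxy)benzyl]oxy}-2-(trimethylsilyl)phenyl trifluoromethanesulfonate; 12 (E)-3-[4-(benzyloxy)phenyl]prop-2-enal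
Product: 16 racemic 2-[4-(benzyloxy)phenyl]-5,7-bis{[4-(benzyloxy)benzyl]oxy}-2H-chromene, via aryne 13 (not isolated), via benzoxete 14 (not isolated), via ortho-quinone methide 15 (not isolated)
Conditions: 12 (3 equiv), CsF (3 equiv), MeCN, 25→50 °C, slow addition of 10
Reagents that add atoms: none
Why: Fluoride removes the silyl group of 10 and triflate leaves, giving aryne 13; the carbonyl oxygen of 12 adds to the aryne carbon remote from the flanking ether (the future C8a) and the aryl anion formed next to that ether (future C4a) collapses onto the oxocarbenium carbon (future C4), a stepwise formal [2+2] addition that gives benzoxete 14. Thermal 4π-electrocyclic opening of 14 gives ortho-quinone methide 15, in which the old C=O bond is broken, and oxa-6π-electrocyclization of its dienone closes the pyran ring (O1–C2) to flav-3-ene 16. The closest known reaction type is the annulation of arynes with α,β-unsaturated aldehydes to 2H-chromenes, and the same addition mode is known for arynes with formamides. Ring closures: the four-membered ring by 4-exo-trig attack of the aryl anion on the oxocarbenium ion, the six-membered ring by disrotatory 6π-electrocyclization (6-endo). The one new stereocentre, C2, forms without control, so 16 is racemic and is resolved in step 7. The step needs regioselective addition to the aryne, secured by the ether oxygen flanking the triple bond (aryne distortion and inductive stabilisation of the anion ortho to oxygen, as with 3-methoxybenzyne), and ring closure before the quinone methide meets a second aryne, secured by slow addition of 10 to excess 12.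

Step 7
Reactants: 16 racemic 2-[4-(benzyloxy)phenyl]-5,7-bis{[4-(benzyloxy)benzyl]oxy}-2H-chromene
Product: 18 (2R,3S)-2-[4-(benzyloxy)phenyl]-5,7-bis{[4-(benzyloxy)benzyl]oxy}chroman-3-ol, via trans-boronate 17 (not isolated)
Conditions: CuCl (5 mol%), (R,R)-Ph-BPE (6 mol%), NaOtBu (10 mol%), B2pin2 (0.55 equiv), MeOH (2 equiv), THF, 0 °C; then H2O2, aq. NaOH, 0→25 °C
Reagents that add atoms: hydrogen peroxide, OO
Why: Kinetic resolution by CuCl/(R,R)-Ph-BPE-catalysed enantioselective protoboration of the styrene-type C3=C4 bond: the ligand-bound Cu–Bpin species should add syn to the matched (2S)-enantiomer of 16 (which has the C2 geometry of the target; the descriptor becomes R in 18) anti to the C2 aryl group with boron at C3, methanol cleaves the benzylic C4–Cu bond and oxidation with retention gives the 2,3-trans alcohol, so C3 is set by the anti addition and the absolute configuration by the ligand, while the (2R)-enantiomer of 16 stays unchanged and is removed by chromatography.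

Step 8
Reactants: 18 (2R,3S)-2-[4-(benzyloxy)phenyl]-5,7-bis{[4-(benzyloxy)benzyl]oxy}chroman-3-ol
Product: 19 (2R,3S)-3-(benzyloxy)-2-[4-(benzyloxy)phenyl]-5,7-bis{[4-(benzyloxy)benzyl]oxy}chromane
Conditions: NaH, BnBr, Bu4NI (cat.), DMF, 0→25 °C
Reagents that add atoms: benzyl bromide, BrCc1ccccc1
Why: Williamson etherification of the secondary alkoxide shields O3 from the organolithium and aryne steps, touches no stereocentre and gives a group that leaves in the final hydrogenolysis.

Step 9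
Reactants: 19 (2R,3S)-3-(benzyloxy)-2-[4-(benzyloxy)phenyl]-5,7-bis{[4-(benzyloxy)benzyl]oxy}chromane
Product: 20 (2R,3S)-3-(benzyloxy)-2-[4-(benzyloxy)phenyl]-5,7-bis{[4-(benzyloxy)benzyl]oxy}-8-bromochromane
Conditions: NBS (1.0 equiv), CH2Cl2, −40→−20 °C
Reagents that add atoms: N-bromosuccinimide, O=C1CCC(=O)N1Br
Why: Electrophilic aromatic bromination of 5,7-dibenzyloxy-type flavans is known to go to C8, which is flanked by one benzylic ether and the ring oxygen, and not to the more crowded C6.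

Step 10
Reactants: 20 (2R,3S)-3-(benzyloxy)-2-[4-(benzyloxy)phenyl]-5,7-bis{[4-(benzyloxy)benzyl]oxy}-8-bromochromane
Product: 22 methyl 2-{(2R,3S)-3-(benzyloxy)-2-[4-(benzyloxy)phenyl]-5,7-bis{[4-(benzyloxy)benzyl]oxy}chroman-8-yl}-2-oxoacetate, via aryllithium 21 (not isolated)
Conditions: n-BuLi (1.1 equiv), THF, −78 °C; cannulation into dimethyl oxalate (4 equiv), THF, −78 °C; aq. NH4Cl
Reagents that add atoms: dimethyl oxalate, COC(=O)C(=O)OC
Why: Bromine–lithium exchange followed by acylation of the aryllithium with excess dimethyl oxalate (inverse addition) should give the aryl α-keto ester, the tetrahedral adduct persisting at −78 °C and preventing a second addition.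

Step 11
Reactants: 22 methyl 2-{(2R,3S)-3-(benzyloxy)-2-[4-(benzyloxy)phenyl]-5,7-bis{[4-(benzyloxy)benzyl]oxy}chroman-8-yl}-2-oxoacetate
Product: 24 methyl (2R,3S,8S,9S)-3-(benzyloxy)-2,8-bis[4-(benzyloxy)phenyl]-5-{[4-(benzyloxy)benzyl]oxy}-9-hydroxy-3,4,8,9-tetrahydro-2H-furo[2,3-h]chromene-9-carboxylate, via 1,5-biradical 23 (not isolated)
Conditions: hν (365 nm), degassed benzene (0.01 M), 25 °C; chromatography
Reagents that add atoms: none
Why: Norrish–Yang photocyclization, known for ortho-benzyloxyphenyl glyoxylates: the excited keto group abstracts a δ-hydrogen from the C7 O–CH2 group and the 1,5-biradical closes the C8–C9 bond; C8 and C9 form together with the aryl group expected cis to OH and trans to the ester (the less crowded closure in a non-hydrogen-bonding solvent), but C2 and C3 are too remote to bias the sense, so the (8S,9S) isomer 24 is separated from its (8R,9R) diastereomer by chromatography.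

Step 12
Reactants: 24 methyl (2R,3S,8S,9S)-3-(benzyloxy)-2,8-bis[4-(benzyloxy)phenyl]-5-{[4-(benzyloxy)benzyl]oxy}-9-hydroxy-3,4,8,9-tetrahydro-2H-furo[2,3-h]chromene-9-carboxylate; 10 3,5-bis{[4-(benzyloxy)benzyl]oxy}-2-(trimethylsilyl)phenyl trifluoromethanesulfonate
Product: 27 (2S,2'R,3'S,8'S)-3'-(benzyloxy)-2',8'-bis[4-(benzyloxy)phenyl]-4,5',6-tris{[4-(benzyloxy)benzyl]oxy}-3',4'-dihydro-2'H,8'H-spiro[1-benzofuran-2,9'-furo[2,3-h]chromen]-3-one, via potassium alkoxide 25 (not isolated), via aryl anion 26 (not isolated)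
Conditions: KH (1.1 equiv), 18-crown-6, THF, 0 °C; then CsF (3 equiv), slow addition of 10 (1.5 equiv), 25→50 °C
Reagents that add atoms: none
Why: Proposed new method: KH converts the tertiary α-hydroxy ester into alkoxide 25, which should add to the aryne released from 10 by fluoride (the same species as 13 in step 6) at the carbon remote from the flanking ether, and the aryl anion 26 formed ortho to the new C–O bond should attack the ester in a 5-exo-trig acyl substitution that expels methoxide and closes the 4,6-dioxygenated benzofuranone; the spiro centre keeps its configuration because the C9–O bond is never broken; the closest known reaction types are the annulation of arynes with methyl salicylates to xanthones and the insertion of arynes into the C–O bond of carboxylic acids.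

Step 13
Reactants: 27 (2S,2'R,3'S,8'S)-3'-(benzyloxy)-2',8'-bis[4-(benzyloxy)phenyl]-4,5',6-tris{[4-(benzyloxy)benzyl]oxy}-3',4'-dihydro-2'H,8'H-spiro[1-benzofuran-2,9'-furo[2,3-h]chromen]-3-one
Product: 28 (2S,2'R,3'S,8'S)-3',4,5',6-tetrahydroxy-2',8'-bis(4-hydroxyphenyl)-3',4'-dihydro-2'H,8'H-spiro[1-benzofuran-2,9'-furo[2,3-h]chromen]-3-one (CNP0228515.1)
Conditions: H2 (1 atm), Pd(OH)2/C, THF–MeOH, 25 °C, stopped at complete debenzylation
Reagents that add atoms: none
Why: Hydrogenolysis should cleave the nine benzylic C–O bonds of the protecting groups (six O-benzyl and three 4-oxybenzyl ethers), while the ring C–O bonds at C2', C8' and the spiro carbon, being secondary or tertiary and hindered, are expected to react more slowly under neutral conditions at 1 atm; no stereocentre is touched.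

Compound list
1 | phloroglucinol | Oc1cc(O)cc(O)c1 | starting material
2 | 4-(benzyloxy)benzyl chloride | ClCc1ccc(OCc2ccccc2)cc1 | starting material
3 | 3,5-bis{[4-(benzyloxy)benzyl]oxy}phenol | Oc1cc(OCc2ccc(OCc3ccccc3)cc2)cc(OCc2ccc(OCc3ccccc3)cc2)c1 | intermediate
4 | 3,5-bis{[4-(benzyloxy)benzyl]oxy}phenyl N-isopropylcarbamate | CC(C)NC(=O)Oc1cc(OCc2ccc(OCc3ccccc3)cc2)cc(OCc2ccc(OCc3ccccc3)cc2)c1 | intermediate
5 | N-(tert-butyldimethylsilyl) derivative of 4 (not isolated) | CC(C)N(C(=O)Oc1cc(OCc2ccc(OCc3ccccc3)cc2)cc(OCc2ccc(OCc3ccccc3)cc2)c1)[Si](C)(C)C(C)(C)C | intermediate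
6 | 2-lithio derivative of 5, lithium between the carbamate and an ether (not isolated) | CC(C)N(C(=O)Oc1cc(OCc2ccc(OCc3ccccc3)cc2)cc(OCc2ccc(OCc3ccccc3)cc2)c1[Li])[Si](C)(C)C(C)(C)C | intermediate
7 | 2-(trimethylsilyl) derivative of 5 (not isolated) | CC(C)N(C(=O)Oc1cc(OCc2ccc(OCc3ccccc3)cc2)cc(OCc2ccc(OCc3ccccc3)cc2)c1[Si](C)(C)C)[Si](C)(C)C(C)(C)C | intermediate
8 | 3,5-bis{[4-(benzyloxy)benzyl]oxy}-2-(trimethylsilyl)phenyl N-isopropylcarbamate | CC(C)NC(=O)Oc1cc(OCc2ccc(OCc3ccccc3)cc2)cc(OCc2ccc(OCc3ccccc3)cc2)c1[Si](C)(C)C | intermediate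
9 | 3,5-bis{[4-(benzyloxy)benzyl]oxy}-2-(trimethylsilyl)phenol (not isolated) | Oc1cc(OCc2ccc(OCc3ccccc3)cc2)cc(OCc2ccc(OCc3ccccc3)cc2)c1[Si](C)(C)C | intermediate
10 | 3,5-bis{[4-(benzyloxy)benzyl]oxy}-2-(trimethylsilyl)phenyl trifluoromethanesulfonate | O=S(=O)(Oc1cc(OCc2ccc(OCc3ccccc3)cc2)cc(OCc2ccc(OCc3ccccc3)cc2)c1[Si](C)(C)C)C(F)(F)F | intermediate
11 | 4-(benzyloxy)benzaldehyde | O=Cc1ccc(OCc2ccccc2)cc1 | starting material
12 | (E)-3-[4-(benzyloxy)phenyl]prop-2-enal | O=C/C=C/c1ccc(OCc2ccccc2)cc1 | intermediate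
13 | 3,5-bis{[4-(benzyloxy)benzyl]oxy}benzyne (1,2-didehydrobenzene, not isolated) | C1#CC(OCc2ccc(OCc3ccccc3)cc2)=CC(OCc2ccc(OCc3ccccc3)cc2)=C1 | intermediate
14 | racemic 2-{(E)-2-[4-(benzyloxy)phenyl]ethenyl}-3,5-bis{[4-(benzyloxy)benzyl]oxy}-2H-benzoxete (not isolated) | O1c2cc(OCc3ccc(OCc4ccccc4)cc3)cc(OCc3ccc(OCc4ccccc4)cc3)c2C1/C=C/c1ccc(OCc2ccccc2)cc1 | intermediate
15 | (6Z)-6-{(2E)-3-[4-(benzyloxy)phenyl]prop-2-en-1-ylidene}-3,5-bis{[4-(benzyloxy)benzyl]oxy}cyclohexa-2,4-dien-1-one (ortho-quinone methide, not isolated) | O=C1C=C(OCc2ccc(OCc3ccccc3)cc2)C=C(OCc2ccc(OCc3ccccc3)cc2)/C1=C/C=C/c1ccc(OCc2ccccc2)cc1 | intermediate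
16 | racemic 2-[4-(benzyloxy)phenyl]-5,7-bis{[4-(benzyloxy)benzyl]oxy}-2H-chromene | C1=Cc2c(OCc3ccc(OCc4ccccc4)cc3)cc(OCc3ccc(OCc4ccccc4)cc3)cc2OC1c1ccc(OCc2ccccc2)cc1 | intermediate
17 | (2S,3S)-2-[4-(benzyloxy)phenyl]-5,7-bis{[4-(benzyloxy)benzyl]oxy}-3-(4,4,5,5-tetramethyl-1,3,2-dioxaborolan-2-yl)chromane (2,3-trans, not isolated) | CC1(C)OB(OC1(C)C)[C@H]1Cc2c(OCc3ccc(OCc4ccccc4)cc3)cc(OCc3ccc(OCc4ccccc4)cc3)cc2O[C@@H]1c1ccc(OCc2ccccc2)cc1 | intermediate
18 | (2R,3S)-2-[4-(benzyloxy)phenyl]-5,7-bis{[4-(benzyloxy)benzyl]oxy}chroman-3-ol | O[C@H]1Cc2c(OCc3ccc(OCc4ccccc4)cc3)cc(OCc3ccc(OCc4ccccc4)cc3)cc2O[C@@H]1c1ccc(OCc2ccccc2)cc1 | intermediate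
19 | (2R,3S)-3-(benzyloxy)-2-[4-(benzyloxy)phenyl]-5,7-bis{[4-(benzyloxy)benzyl]oxy}chromane | C(c1ccccc1)O[C@H]1Cc2c(OCc3ccc(OCc4ccccc4)cc3)cc(OCc3ccc(OCc4ccccc4)cc3)cc2O[C@@H]1c1ccc(OCc2ccccc2)cc1 | intermediate
20 | (2R,3S)-3-(benzyloxy)-2-[4-(benzyloxy)phenyl]-5,7-bis{[4-(benzyloxy)benzyl]oxy}-8-bromochromane | C(c1ccccc1)O[C@H]1Cc2c(OCc3ccc(OCc4ccccc4)cc3)cc(OCc3ccc(OCc4ccccc4)cc3)c(Br)c2O[C@@H]1c1ccc(OCc2ccccc2)cc1 | intermediate
21 | 8-lithio analogue of 20 (not isolated) | C(c1ccccc1)O[C@H]1Cc2c(OCc3ccc(OCc4ccccc4)cc3)cc(OCc3ccc(OCc4ccccc4)cc3)c([Li])c2O[C@@H]1c1ccc(OCc2ccccc2)cc1 | intermediate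
22 | methyl 2-{(2R,3S)-3-(benzyloxy)-2-[4-(benzyloxy)phenyl]-5,7-bis{[4-(benzyloxy)benzyl]oxy}chroman-8-yl}-2-oxoacetate | C(c1ccccc1)O[C@H]1Cc2c(OCc3ccc(OCc4ccccc4)cc3)cc(OCc3ccc(OCc4ccccc4)cc3)c(C(=O)C(=O)OC)c2O[C@@H]1c1ccc(OCc2ccccc2)cc1 | intermediate
23 | 1,5-biradical from 22: hydroxy(methoxycarbonyl)methyl radical at C8 and aryl(oxy)methyl radical on O7 (not isolated) | C(c1ccccc1)O[C@H]1Cc2c(OCc3ccc(OCc4ccccc4)cc3)cc(O[CH]c3ccc(OCc4ccccc4)cc3)c([C](O)C(=O)OC)c2O[C@@H]1c1ccc(OCc2ccccc2)cc1 | intermediate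
24 | methyl (2R,3S,8S,9S)-3-(benzyloxy)-2,8-bis[4-(benzyloxy)phenyl]-5-{[4-(benzyloxy)benzyl]oxy}-9-hydroxy-3,4,8,9-tetrahydro-2H-furo[2,3-h]chromene-9-carboxylate | C(c1ccccc1)O[C@H]1Cc2c(OCc3ccc(OCc4ccccc4)cc3)cc3O[C@@H](c4ccc(OCc5ccccc5)cc4)[C@](O)(C(=O)OC)c3c2O[C@@H]1c1ccc(OCc2ccccc2)cc1 | intermediate
25 | potassium alkoxide of 24 (potassium on O9, configuration of 24 unchanged, not isolated) | C(c1ccccc1)O[C@H]1Cc2c(OCc3ccc(OCc4ccccc4)cc3)cc3O[C@@H](c4ccc(OCc5ccccc5)cc4)[C@](O[K])(C(=O)OC)c3c2O[C@@H]1c1ccc(OCc2ccccc2)cc1 | intermediate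
26 | O9-aryl ether of 24 carrying a 2-potassio-3,5-bis{[4-(benzyloxy)benzyl]oxy}phenyl group (aryl anion ortho to the new C–O bond and to an ether, configuration of 24 unchanged, not isolated) | C(c1ccccc1)O[C@H]1Cc2c(OCc3ccc(OCc4ccccc4)cc3)cc3O[C@@H](c4ccc(OCc5ccccc5)cc4)[C@](Oc4cc(OCc5ccc(OCc6ccccc6)cc5)cc(OCc5ccc(OCc6ccccc6)cc5)c4[K])(C(=O)OC)c3c2O[C@@H]1c1ccc(OCc2ccccc2)cc1 | intermediate
27 | (2S,2'R,3'S,8'S)-3'-(benzyloxy)-2',8'-bis[4-(benzyloxy)phenyl]-4,5',6-tris{[4-(benzyloxy)benzyl]oxy}-3',4'-dihydro-2'H,8'H-spiro[1-benzofuran-2,9'-furo[2,3-h]chromen]-3-one | C(c1ccccc1)O[C@H]1Cc2c(OCc3ccc(OCc4ccccc4)cc3)cc3O[C@@H](c4ccc(OCc5ccccc5)cc4)[C@@]4(Oc5cc(OCc6ccc(OCc7ccccc7)cc6)cc(OCc6ccc(OCc7ccccc7)cc6)c5C4=O)c3c2O[C@@H]1c1ccc(OCc2ccccc2)cc1 | intermediate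
28 | (2S,2'R,3'S,8'S)-3',4,5',6-tetrahydroxy-2',8'-bis(4-hydroxyphenyl)-3',4'-dihydro-2'H,8'H-spiro[1-benzofuran-2,9'-furo[2,3-h]chromen]-3-one (CNP0228515.1) | O[C@H]1Cc2c(O)cc3O[C@@H](c4ccc(O)cc4)[C@@]4(Oc5cc(O)cc(O)c5C4=O)c3c2O[C@@H]1c1ccc(O)cc1 | target

Total step count: 13
Longest linear sequence: 12 steps (steps 1–4 and 6–13, from 1 to 28); step 5 is a one-step side branch.

Steps most likely to fail

1. Step 12 (Proposed new method). The hindered tertiary alkoxide may add too slowly to the aryne, or the aryl anion may be protonated before it reaches the ester, so that the aryne is lost to self-reaction or a simple aryl ether forms without ring closure.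
Fallback with known chemistry, setting out from 24 and returning at 27: 5-fluorobenzene-1,3-diol is alkylated with 2 (K2CO3, DMF) to 1-fluoro-3,5-bis{[4-(benzyloxy)benzyl]oxy}benzene F1. Bromination with NBS (MeCN, 0 °C) at the position between fluorine and an ether gives 2-bromo-1-fluoro-3,5-bis{[4-(benzyloxy)benzyl]oxy}benzene F2. Bromine–lithium exchange (n-BuLi, THF, −78 °C) gives (2-fluoro-4,6-bis{[4-(benzyloxy)benzyl]oxy}phenyl)lithium F3. Used in excess, F3 first deprotonates the hydroxyl of 24 and then acylates at the ester to give the (2R,3S,8S,9S) α-hydroxy ketone F4. K2CO3 in DMF at 60 °C should then close the benzofuranone by intramolecular nucleophilic aromatic substitution of fluoride by the tertiary alkoxide, with retention at the spiro carbon, giving 27.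

2. Step 6 (key step). The ortho-quinone methide may be intercepted by a second aryne before it cyclizes, or the electron-rich, hindered aryne may add the aldehyde oxygen inefficiently and be consumed by other pathways.
Fallback setting out from 10 and returning at 16: aryne 13 is generated from 10 (CsF, THF, 65 °C) in the presence of commercial (E)-4-(benzyloxy)cinnamic acid. The known insertion of arynes into the C–O bond of carboxylic acids (O–H addition, then acyl transfer to the aryl anion) forms the same two ring-A bonds and gives (E)-1-(2-hydroxy-4,6-bis{[4-(benzyloxy)benzyl]oxy}phenyl)-3-[4-(benzyloxy)phenyl]prop-2-en-1-one F5. 1,2-Reduction (NaBH4, CeCl3·7H2O, MeOH–THF, 0 °C) gives the racemic allylic alcohol 1-(2-hydroxy-4,6-bis{[4-(benzyloxy)benzyl]oxy}phenyl)-3-[4-(benzyloxy)phenyl]prop-2-en-1-ol F6. On mild acid treatment (cat. AcOH or silica gel) F6 should lose water to the ortho-quinone methide 15, which cyclizes to 16.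

3. Step 11. The excited keto ester may be quenched by charge transfer from the electron-rich rings, so that δ-hydrogen abstraction is inefficient. The C2–H is also a δ-hydrogen; its abstraction cannot lead to ring closure, but reversible hydrogen transfer there could erode the C2 configuration. Closure of the biradical also has no facial preference relative to C2/C3, so at best half of the material has the required sense.
Fallback setting out from 22 and returning at 24: a ground-state anionic cyclization. Lithium 2,2,6,6-tetramethylpiperidide (THF, −78→−20 °C) deprotonates the C7 O–CH2 group next to the keto ester. The resulting α-lithiated ether F7 adds 5-exo-trig to the ketone, as known for ortho-benzyloxyaryl ketones, and gives 24 after NH4Cl quench. The aryl group is again expected cis to the alkoxide, and the (8S,9S) isomer is again separated by chromatography.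

Further compounds
F1 | step 12 | 1-fluoro-3,5-bis{[4-(benzyloxy)benzyl]oxy}benzene | Fc1cc(OCc2ccc(OCc3ccccc3)cc2)cc(OCc2ccc(OCc3ccccc3)cc2)c1
F2 | step 12 | 2-bromo-1-fluoro-3,5-bis{[4-(benzyloxy)benzyl]oxy}benzene | Fc1cc(OCc2ccc(OCc3ccccc3)cc2)cc(OCc2ccc(OCc3ccccc3)cc2)c1Br
F3 | step 12 | (2-fluoro-4,6-bis{[4-(benzyloxy)benzyl]oxy}phenyl)lithium | [Li]c1c(F)cc(OCc2ccc(OCc3ccccc3)cc2)cc1OCc1ccc(OCc2ccccc2)cc1
F4 | step 12 | (2-fluoro-4,6-bis{[4-(benzyloxy)benzyl]oxy}phenyl) [(2R,3S,8S,9S)-3-(benzyloxy)-2,8-bis[4-(benzyloxy)phenyl]-5-{[4-(benzyloxy)benzyl]oxy}-9-hydroxy-3,4,8,9-tetrahydro-2H-furo[2,3-h]chromen-9-yl] ketone | C(c1ccccc1)O[C@H]1Cc2c(OCc3ccc(OCc4ccccc4)cc3)cc3O[C@@H](c4ccc(OCc5ccccc5)cc4)[C@](O)(C(=O)c4c(F)cc(OCc5ccc(OCc6ccccc6)cc5)cc4OCc4ccc(OCc5ccccc5)cc4)c3c2O[C@@H]1c1ccc(OCc2ccccc2)cc1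
F5 | step 6 | (E)-1-(2-hydroxy-4,6-bis{[4-(benzyloxy)benzyl]oxy}phenyl)-3-[4-(benzyloxy)phenyl]prop-2-en-1-one | O=C(/C=C/c1ccc(OCc2ccccc2)cc1)c1c(O)cc(OCc2ccc(OCc3ccccc3)cc2)cc1OCc1ccc(OCc2ccccc2)cc1
F6 | step 6 | racemic (E)-1-(2-hydroxy-4,6-bis{[4-(benzyloxy)benzyl]oxy}phenyl)-3-[4-(benzyloxy)phenyl]prop-2-en-1-ol | OC(/C=C/c1ccc(OCc2ccccc2)cc1)c1c(O)cc(OCc2ccc(OCc3ccccc3)cc2)cc1OCc1ccc(OCc2ccccc2)cc1
F7 | step 11 | α-lithiated ether of 22 (lithium on the benzylic carbon of the C7 ether) | C(c1ccccc1)O[C@H]1Cc2c(OCc3ccc(OCc4ccccc4)cc3)cc(O[CH]([Li])c3ccc(OCc4ccccc4)cc3)c(C(=O)C(=O)OC)c2O[C@@H]1c1ccc(OCc2ccccc2)cc1
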